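**Plan**

Locants (germacranolide style): ring C1–C10; C1=C10 carries C14 (CH2OAc), C4=C5 carries C15 (CH2O‑acyl), ring‑fusion C7 carries C11(=C13H2)–C12(=O)–O–C8.
Cuts (retro): both allylic esters and C11=C13; the lactone bond O–C12, leaving an 8‑ketone with a CH2CO2Me arm on C7; the ring bond C6–C7, whose ends are re‑tied through a CO2 bridge (C7–C(=O)–O–C6) to a 12‑membered allyl β‑keto lactone; that lactone C–O bond; C1=C10 (olefination); C3–C4 (carbocupration).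
Enabling feature: C6 is the terminus of the allyl unit C4=C5–C6 and C7 is α to C8 (the lactone carbinol carbon taken at the ketone level). C6–C7 is therefore an allyl–enolate bond, and two atoms (C and O) can be excised from a 12‑membered ring to leave the 10‑membered carbocycle.
Forward: open chain with both trisubstituted olefins fixed → 12‑membered lactone by acylketene capture → Pd‑catalysed decarboxylative ring contraction to the cyclodecadienone → trans γ‑lactone → α‑methylene → acetate, then the 2‑(hydroxymethyl)acrylate.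
Stereochemistry: ring‑trans C4=C5 (CIP Z) from syn‑carbocupration of a 2‑ynoate; ring‑cis C1=C10 (CIP E) from an E‑selective Horner–Wadsworth–Emmons reaction; C7 (R) from the chiral ligand in the ring contraction; C8 (S) from a CBS reduction, with lactonisation turning any 7S material into a separable cis‑lactone.

Key step: step 14

Remark: the sense of induction of the chiral ligand in step 14 is assumed, not derived; the antipodal ligand is taken if the first run shows the 7S sense. TBDPS = tert‑butyldiphenylsilyl, TBS = tert‑butyldimethylsilyl, TES = triethylsilyl.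

**Route**

Step 1
Reactants: 1 tert‑butyl(diphenyl)(prop‑2‑yn‑1‑yloxy)silane
Product: 2 methyl 4‑(TBDPS‑oxy)but‑2‑ynoate
Conditions: n‑BuLi (1.05 equiv), THF, −78 °C; ClCO2Me, −78 → 0 °C
Reagents that add atoms: methyl chloroformate, COC(=O)Cl
Why: C‑acylation of a lithium acetylide with a chloroformate is the standard route to 2‑ynoates and the silyl ether is inert to it.

Step 2
Reactants: 2 methyl 4‑(TBDPS‑oxy)but‑2‑ynoate; 3 [2‑(1,3‑dioxan‑2‑yl)ethyl]magnesium bromide (commercial 0.5 M THF solution)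
Product: 4 methyl (2Z)‑3‑[(TBDPS‑oxy)methyl]‑5‑(1,3‑dioxan‑2‑yl)pent‑2‑enoate
Conditions: 3 (1.3 equiv), CuBr·SMe2 (1.3 equiv), THF, −45 °C; then 2, −78 °C, 2 h; MeOH then aq NH4Cl at −78 °C
Reagents that add atoms: none
Why: syn‑carbocupration of the ynoate puts the new alkyl group and the incoming proton cis, so CH2OSi and CO2Me end up cis (2Z); protonation at −78 °C should prevent isomerisation of the alkenylcopper through the allenoate.

Step 3
Reactants: 4 methyl (2Z)‑3‑[(TBDPS‑oxy)methyl]‑5‑(1,3‑dioxan‑2‑yl)pent‑2‑enoate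
Product: 5 methyl (2Z)‑3‑[(TBDPS‑oxy)methyl]‑6‑oxohex‑2‑enoate
Conditions: 2 M aq HCl/THF (1:4), 40 °C
Reagents that add atoms: water, O
Why: acid‑catalysed acetal hydrolysis frees the aldehyde, while the TBDPS ether and the β,β‑disubstituted enoate should tolerate dilute acid.

Step 4
Reactants: 6 trimethyl phosphonoacetate; 7 tert‑butyl bromoacetate
Product: 8 4‑tert‑butyl 1‑methyl 2‑(dimethoxyphosphoryl)butanedioate (racemic)
Conditions: NaH (1.0 equiv), THF, 0 °C; then 7, 0 → 23 °C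
Reagents that add atoms: none
Why: C‑alkylation of the phosphonoacetate anion with an α‑bromo ester gives a phosphonosuccinate whose two esters can be told apart.

Step 5
Reactants: 5 methyl (2Z)‑3‑[(TBDPS‑oxy)methyl]‑6‑oxohex‑2‑enoate; 8 4‑tert‑butyl 1‑methyl 2‑(dimethoxyphosphoryl)butanedioate
Product: 9 4‑tert‑butyl 1‑methyl (2E)‑2‑{(4Z)‑6‑methoxy‑6‑oxo‑4‑[(TBDPS‑oxy)methyl]hex‑4‑en‑1‑ylidene}butanedioate
Conditions: NaH (1.05 equiv), 8, THF, 0 °C; then 5, 0 → 23 °C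
Reagents that add atoms: none
Why: the Horner–Wadsworth–Emmons olefination with an α‑substituted phosphonoacetate is E‑selective, which places CO2Me (C14) trans and the CH2CO2tBu arm (C9) cis to the chain, the relationship that becomes the ring‑cis C1=C10 olefin.

Step 6
Reactants: 9 4‑tert‑butyl 1‑methyl (2E)‑2‑{(4Z)‑6‑methoxy‑6‑oxo‑4‑[(TBDPS‑oxy)methyl]hex‑4‑en‑1‑ylidene}butanedioate
Product: 10 (3E,7Z)‑9‑methoxy‑3‑(methoxycarbonyl)‑9‑oxo‑7‑[(TBDPS‑oxy)methyl]nona‑3,7‑dienoic acid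
Conditions: CF3CO2H/CH2Cl2 (1:4), 0 → 23 °C
Reagents that add atoms: none
Why: acidolysis of the tert‑butyl ester frees only the non‑conjugated acid; both olefins are deactivated enoates and a primary TBDPS ether should survive the acid.

Step 7
Reactants: 10 (3E,7Z)‑9‑methoxy‑3‑(methoxycarbonyl)‑9‑oxo‑7‑[(TBDPS‑oxy)methyl]nona‑3,7‑dienoic acid
Product: 12 (4E)‑4‑{(4Z)‑6‑hydroxy‑4‑[(TBDPS‑oxy)methyl]hex‑4‑en‑1‑ylidene}oxolan‑2‑one, via diol acid 11 (not isolated)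
Conditions: i‑Bu2AlH (6 equiv), CH2Cl2, −78 °C; aq potassium sodium tartrate; then 1 M HCl, 23 °C
Reagents that add atoms: none
Why: in this hydride reduction the aluminium carboxylate should stay inert at −78 °C while both conjugated methyl esters go to allylic alcohols, and on acidification only the C14 hydroxyl can close a five‑membered lactone, which leaves the C6 hydroxyl as the only free alcohol.

Step 8
Reactants: 12 (4E)‑4‑{(4Z)‑6‑hydroxy‑4‑[(TBDPS‑oxy)methyl]hex‑4‑en‑1‑ylidene}oxolan‑2‑one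
Product: 13 (4E)‑4‑{(4Z)‑4‑[(TBDPS‑oxy)methyl]‑6‑(TES‑oxy)hex‑4‑en‑1‑ylidene}oxolan‑2‑one
Conditions: Et3SiCl, imidazole, CH2Cl2, 0 °C
Reagents that add atoms: chlorotriethylsilane, CC[Si](Cl)(CC)CC
Why: silylation of the single primary alcohol gives a temporary ether that can later be removed beside TBS and TBDPS ethers.

Step 9
Reactants: 13 (4E)‑4‑{(4Z)‑4‑[(TBDPS‑oxy)methyl]‑6‑(TES‑oxy)hex‑4‑en‑1‑ylidene}oxolan‑2‑one
Product: 16 (3E,7Z)‑3‑[(TBS‑oxy)methyl]‑7‑[(TBDPS‑oxy)methyl]‑9‑(TES‑oxy)nona‑3,7‑dienoic acid, via lithium carboxylate 14 (not isolated), via silyl ester 15 (not isolated)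
Conditions: LiOH·H2O, THF/H2O, 0 → 23 °C; evaporation; t‑BuMe2SiCl (3 equiv), imidazole, DMF, 23 °C; then K2CO3, MeOH/THF/H2O, 0 °C; pH 5 buffer
Reagents that add atoms: lithium hydroxide, [Li+].[OH-]; tert‑butylchlorodimethylsilane, CC(C)(C)[Si](C)(C)Cl
Why: saponification opens the lactone, silylation of the carboxylate salt traps the C14 hydroxyl before it can re‑lactonise, and the labile silyl ester is then hydrolysed selectively to the free acid.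

Step 10
Reactants: 16 (3E,7Z)‑3‑[(TBS‑oxy)methyl]‑7‑[(TBDPS‑oxy)methyl]‑9‑(TES‑oxy)nona‑3,7‑dienoic acid; 17 3‑tert‑butoxy‑3‑oxopropanoic acid
Product: 19 tert‑butyl (5E,9Z)‑3‑oxo‑5‑[(TBS‑oxy)methyl]‑9‑[(TBDPS‑oxy)methyl]‑11‑(TES‑oxy)undeca‑5,9‑dienoate, via acyl imidazolide 18 (not isolated)
Conditions: 1,1'‑carbonyldiimidazole, THF, 23 °C; then 17, MgCl2, Et3N, MeCN/THF, 23 → 40 °C; aq citric acid
Reagents that add atoms: none
Why: the decarboxylative Claisen condensation of a magnesium malonate half ester with an acyl imidazolide (Masamune conditions) builds the β‑keto ester under nearly neutral conditions that should not move the β,γ‑double bond into conjugation.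

Step 11
Reactants: 19 tert‑butyl (5E,9Z)‑3‑oxo‑5‑[(TBS‑oxy)methyl]‑9‑[(TBDPS‑oxy)methyl]‑11‑(TES‑oxy)undeca‑5,9‑dienoate
Product: 20 tert‑butyl (5E,9Z)‑11‑hydroxy‑3‑oxo‑5‑[(TBS‑oxy)methyl]‑9‑[(TBDPS‑oxy)methyl]undeca‑5,9‑dienoate
Conditions: pyridinium p‑toluenesulfonate (0.2 equiv), MeOH/CH2Cl2, 0 °C
Reagents that add atoms: none
Why: acid‑catalysed solvolysis removes a primary triethylsilyl ether much faster than primary TBS and TBDPS ethers.

Step 12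
Reactants: 20 tert‑butyl (5E,9Z)‑11‑hydroxy‑3‑oxo‑5‑[(TBS‑oxy)methyl]‑9‑[(TBDPS‑oxy)methyl]undeca‑5,9‑dienoate
Product: 22 (6E,10Z)‑6‑[(TBS‑oxy)methyl]‑10‑[(TBDPS‑oxy)methyl]‑1‑oxacyclododeca‑6,10‑diene‑2,4‑dione, via acylketene 21 (not isolated)
Conditions: toluene, 110 °C, slow addition to a final 1 mM, N2 sweep
Reagents that add atoms: none
Why: thermal loss of tert‑butanol from the β‑keto ester gives an acylketene that the remote primary allylic alcohol should trap at high dilution (acylketene macrolactonisation), closing a 12‑membered ring that is large enough for the ring‑trans C4=C5 olefin.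

Step 13
Reactants: 22 (6E,10Z)‑6‑[(TBS‑oxy)methyl]‑10‑[(TBDPS‑oxy)methyl]‑1‑oxacyclododeca‑6,10‑diene‑2,4‑dione; 23 methyl bromoacetate
Product: 24 methyl 2‑{(6E,10Z)‑2,4‑dioxo‑6‑[(TBS‑oxy)methyl]‑10‑[(TBDPS‑oxy)methyl]‑1‑oxacyclododeca‑6,10‑dien‑3‑yl}acetate (C3 labile)
Conditions: K2CO3, acetone, 23 °C
Reagents that add atoms: none
Why: enolate alkylation occurs selectively at the doubly activated C3–H of the β‑keto lactone (C7) under mild carbonate conditions; the new centre is configurationally labile and of no consequence yet.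

Step 14
Reactants: 24 methyl 2‑{(6E,10Z)‑2,4‑dioxo‑6‑[(TBS‑oxy)methyl]‑10‑[(TBDPS‑oxy)methyl]‑1‑oxacyclododeca‑6,10‑dien‑3‑yl}acetate
Product: 25 methyl 2‑{(1R,3Z,7E)‑10‑oxo‑4‑[(TBDPS‑oxy)methyl]‑8‑[(TBS‑oxy)methyl]cyclodeca‑3,7‑dien‑1‑yl}acetate
Conditions: Pd2(dba)3·CHCl3 (5 mol %), (R,R)‑ANDEN‑phenyl bis(2‑diphenylphosphinobenzamide) ligand (12 mol %), 1,4‑dioxane, 23 °C, slow addition to 2 mM
Reagents that add atoms: none
Why: Proposed new method: Pd(0) ionises the allylic C–O bond of the 12‑membered lactone to a zwitterion in which the π‑allyl unit (C6–C5–C4) and the β‑keto carboxylate stay joined through C8–C9–C10=C1–C2–C3; loss of CO2 gives the Pd enolate regiospecifically at C7, and C7 bonds to the primary allyl terminus C6, so the ring contracts from 12 to 10 atoms with extrusion of the two bridge atoms. The closest known reactions are the Tsuji–Saegusa decarboxylative allylation of allyl β‑keto esters, its asymmetric variant with this ligand class, and the Pd‑catalysed decarboxylative ring contraction of cyclic allylic carbamates and carbonates; new here is the use on a macrocyclic allyl β‑keto lactone to make a medium carbocycle. The only ring closed is the ten‑membered carbocycle, by attack of the tethered enolate on the allyl terminus that carried the lactone oxygen (exo with respect to the departing palladium); attack at the tertiary terminus C4 would give an eight‑membered ring with a quaternary centre and is disfavoured sterically. The new stereocentre C7 is set by the chiral ligand, which differentiates the faces of the prochiral enolate in the C–C bond‑forming step, and is expected to be enriched in the R sense with the matched ligand. The step needs C7 rather than C9 attack (regiospecific enolate generation by decarboxylation and fast ion‑pair collapse in a non‑polar solvent), retention of the C4=C5 geometry (the C3 chain is syn in the π‑allyl and syn–anti exchange would need η1 bonding at the tertiary carbon), and ring contraction rather than oligomerisation or diene formation (high dilution, no added base).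

Step 15
Reactants: 25 methyl 2‑{(1R,3Z,7E)‑10‑oxo‑4‑[(TBDPS‑oxy)methyl]‑8‑[(TBS‑oxy)methyl]cyclodeca‑3,7‑dien‑1‑yl}acetate
Product: 27 (3aR,5Z,9E,11aS)‑6‑[(TBDPS‑oxy)methyl]‑10‑[(TBS‑oxy)methyl]‑3a,4,7,8,11,11a‑hexahydrocyclodeca[b]furan‑2(3H)‑one, via hydroxy ester 26 (not isolated)
Conditions: (R)‑2‑methyl‑CBS‑oxazaborolidine (0.3 equiv), catecholborane (1.5 equiv), toluene, −78 °C; MeOH; then DBU (0.1 equiv), CH2Cl2, 23 °C; chromatography
Reagents that add atoms: none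
Why: the Corey–Bakshi–Shibata reduction should deliver hydride to the ketone face fixed by the catalyst (branched C7 as the large group) to give the 8S alcohol, which closes the trans‑fused γ‑lactone onto the methyl ester; any 7S ketone ends as the diastereomeric cis‑lactone and is removed here.

Step 16
Reactants: 27 (3aR,5Z,9E,11aS)‑6‑[(TBDPS‑oxy)methyl]‑10‑[(TBS‑oxy)methyl]‑3a,4,7,8,11,11a‑hexahydrocyclodeca[b]furan‑2(3H)‑one
Product: 30 (3aR,5Z,9E,11aS)‑6‑[(TBDPS‑oxy)methyl]‑10‑[(TBS‑oxy)methyl]‑3‑methylidene‑3a,4,7,8,11,11a‑hexahydrocyclodeca[b]furan‑2(3H)‑one, via Mannich base 28 (not isolated), via methiodide 29 (not isolated)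
Conditions: LiN(SiMe3)2, THF, −78 °C; CH2=NMe2+ I−, −78 → 0 °C; then MeI, MeOH, 23 °C; then aq NaHCO3/CH2Cl2
Reagents that add atoms: N,N‑dimethylmethyleneiminium iodide, C=[N+](C)C.[I-]
Why: aminomethylation of the lactone enolate (Mannich reaction) followed by quaternisation and β‑elimination is the standard α‑methylenation of γ‑butyrolactones, and the lactone α‑carbon is the only acidic site left.

Step 17
Reactants: 30 (3aR,5Z,9E,11aS)‑6‑[(TBDPS‑oxy)methyl]‑10‑[(TBS‑oxy)methyl]‑3‑methylidene‑3a,4,7,8,11,11a‑hexahydrocyclodeca[b]furan‑2(3H)‑one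
Product: 31 (3aR,5Z,9E,11aS)‑6‑[(TBDPS‑oxy)methyl]‑10‑(hydroxymethyl)‑3‑methylidene‑3a,4,7,8,11,11a‑hexahydrocyclodeca[b]furan‑2(3H)‑one
Conditions: HF·pyridine, pyridine, THF, 0 °C
Reagents that add atoms: none
Why: buffered HF desilylation removes the primary TBS ether much faster than the TBDPS ether and should spare the acid‑sensitive 1,5‑diene and the α‑methylene lactone.

Step 18
Reactants: 31 (3aR,5Z,9E,11aS)‑6‑[(TBDPS‑oxy)methyl]‑10‑(hydroxymethyl)‑3‑methylidene‑3a,4,7,8,11,11a‑hexahydrocyclodeca[b]furan‑2(3H)‑one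
Product: 32 [(3aR,5Z,9E,11aS)‑6‑[(TBDPS‑oxy)methyl]‑3‑methylidene‑2‑oxo‑2,3,3a,4,7,8,11,11a‑octahydrocyclodeca[b]furan‑10‑yl]methyl acetate
Conditions: Ac2O, pyridine, DMAP (cat.), CH2Cl2, 0 °C
Reagents that add atoms: acetic anhydride, CC(=O)OC(C)=O
Why: O‑acylation of the single free primary allylic alcohol installs the C14 acetate.

Step 19
Reactants: 32 [(3aR,5Z,9E,11aS)‑6‑[(TBDPS‑oxy)methyl]‑3‑methylidene‑2‑oxo‑2,3,3a,4,7,8,11,11a‑octahydrocyclodeca[b]furan‑10‑yl]methyl acetate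
Product: 33 [(3aR,5Z,9E,11aS)‑6‑(hydroxymethyl)‑3‑methylidene‑2‑oxo‑2,3,3a,4,7,8,11,11a‑octahydrocyclodeca[b]furan‑10‑yl]methyl acetate
Conditions: Bu4NF/AcOH (1:1), THF, 0 → 23 °C
Reagents that add atoms: none
Why: acetic acid‑buffered fluoride desilylation cleaves the TBDPS ether without acetate migration or conjugate addition to the α‑methylene lactone.

Step 20
Reactants: 34 ethyl 2‑(hydroxymethyl)prop‑2‑enoate
Product: 35 ethyl 2‑[(TBS‑oxy)methyl]prop‑2‑enoate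
Conditions: t‑BuMe2SiCl, imidazole, CH2Cl2, 0 → 23 °C
Reagents that add atoms: tert‑butylchlorodimethylsilane, CC(C)(C)[Si](C)(C)Cl
Why: silylation masks the hydroxyl so that the acid made from it cannot esterify itself.

Step 21
Reactants: 35 ethyl 2‑[(TBS‑oxy)methyl]prop‑2‑enoate
Product: 36 2‑[(TBS‑oxy)methyl]prop‑2‑enoic acid
Conditions: LiOH·H2O, THF/H2O, 0 °C; 1 M HCl to pH 4
Reagents that add atoms: lithium hydroxide, [Li+].[OH-]
Why: saponification of the ethyl ester at 0 °C leaves the primary TBS ether in place.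

Step 22
Reactants: 33 [(3aR,5Z,9E,11aS)‑6‑(hydroxymethyl)‑3‑methylidene‑2‑oxo‑2,3,3a,4,7,8,11,11a‑octahydrocyclodeca[b]furan‑10‑yl]methyl acetate; 36 2‑[(TBS‑oxy)methyl]prop‑2‑enoic acid
Product: 37 [(3aR,5Z,9E,11aS)‑10‑(acetoxymethyl)‑3‑methylidene‑2‑oxo‑2,3,3a,4,7,8,11,11a‑octahydrocyclodeca[b]furan‑6‑yl]methyl 2‑[(TBS‑oxy)methyl]prop‑2‑enoate
Conditions: EDC·HCl, DMAP (0.2 equiv), CH2Cl2, 0 → 23 °C
Reagents that add atoms: none
Why: carbodiimide/DMAP (Steglich) esterification joins the primary allylic alcohol to the protected acrylic acid under neutral conditions.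

Step 23
Reactants: 37 [(3aR,5Z,9E,11aS)‑10‑(acetoxymethyl)‑3‑methylidene‑2‑oxo‑2,3,3a,4,7,8,11,11a‑octahydrocyclodeca[b]furan‑6‑yl]methyl 2‑[(TBS‑oxy)methyl]prop‑2‑enoate
Product: 38 [(3aR,5Z,9E,11aS)‑10‑(acetoxymethyl)‑3‑methylidene‑2‑oxo‑2,3,3a,4,7,8,11,11a‑octahydrocyclodeca[b]furan‑6‑yl]methyl 2‑(hydroxymethyl)prop‑2‑enoate
Conditions: HF·pyridine, pyridine, THF, 0 → 23 °C
Reagents that add atoms: none
Why: buffered HF desilylation removes the last silyl ether and should leave the acetate, the acrylate and the α‑methylene lactone intact.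

**Compound list**

1 | tert‑butyl(diphenyl)(prop‑2‑yn‑1‑yloxy)silane | C#CCO[Si](c1ccccc1)(c1ccccc1)C(C)(C)C | starting material
2 | methyl 4‑(TBDPS‑oxy)but‑2‑ynoate | COC(=O)C#CCO[Si](c1ccccc1)(c1ccccc1)C(C)(C)C | intermediate
3 | [2‑(1,3‑dioxan‑2‑yl)ethyl]magnesium bromide | Br[Mg]CCC1OCCCO1 | starting material
4 | methyl (2Z)‑3‑[(TBDPS‑oxy)methyl]‑5‑(1,3‑dioxan‑2‑yl)pent‑2‑enoate | COC(=O)/C=C(/CCC1OCCCO1)CO[Si](c1ccccc1)(c1ccccc1)C(C)(C)C | intermediate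
5 | methyl (2Z)‑3‑[(TBDPS‑oxy)methyl]‑6‑oxohex‑2‑enoate | COC(=O)/C=C(/CCC=O)CO[Si](c1ccccc1)(c1ccccc1)C(C)(C)C | intermediate
6 | trimethyl phosphonoacetate | COC(=O)CP(=O)(OC)OC | starting material
7 | tert‑butyl bromoacetate | BrCC(=O)OC(C)(C)C | starting material
8 | 4‑tert‑butyl 1‑methyl 2‑(dimethoxyphosphoryl)butanedioate (racemic) | COC(=O)C(CC(=O)OC(C)(C)C)P(=O)(OC)OC | intermediate
9 | 4‑tert‑butyl 1‑methyl (2E)‑2‑{(4Z)‑6‑methoxy‑6‑oxo‑4‑[(TBDPS‑oxy)methyl]hex‑4‑en‑1‑ylidene}butanedioate | COC(=O)/C=C(/CC/C=C(/C(=O)OC)CC(=O)OC(C)(C)C)CO[Si](c1ccccc1)(c1ccccc1)C(C)(C)C | intermediate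
10 | (3E,7Z)‑9‑methoxy‑3‑(methoxycarbonyl)‑9‑oxo‑7‑[(TBDPS‑oxy)methyl]nona‑3,7‑dienoic acid | COC(=O)/C=C(/CC/C=C(/C(=O)OC)CC(=O)O)CO[Si](c1ccccc1)(c1ccccc1)C(C)(C)C | intermediate
11 | (3E,7Z)‑9‑hydroxy‑3‑(hydroxymethyl)‑7‑[(TBDPS‑oxy)methyl]nona‑3,7‑dienoic acid | OC/C=C(/CC/C=C(/CO)CC(=O)O)CO[Si](c1ccccc1)(c1ccccc1)C(C)(C)C | intermediate
12 | (4E)‑4‑{(4Z)‑6‑hydroxy‑4‑[(TBDPS‑oxy)methyl]hex‑4‑en‑1‑ylidene}oxolan‑2‑one | OC/C=C(/CC/C=C1/COC(=O)C1)CO[Si](c1ccccc1)(c1ccccc1)C(C)(C)C | intermediate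
13 | (4E)‑4‑{(4Z)‑4‑[(TBDPS‑oxy)methyl]‑6‑(TES‑oxy)hex‑4‑en‑1‑ylidene}oxolan‑2‑one | CC[Si](CC)(CC)OC/C=C(/CC/C=C1/COC(=O)C1)CO[Si](c1ccccc1)(c1ccccc1)C(C)(C)C | intermediate
14 | lithium (3E,7Z)‑3‑(hydroxymethyl)‑7‑[(TBDPS‑oxy)methyl]‑9‑(TES‑oxy)nona‑3,7‑dienoate | CC[Si](CC)(CC)OC/C=C(/CC/C=C(/CO)CC(=O)[O-])CO[Si](c1ccccc1)(c1ccccc1)C(C)(C)C.[Li+] | intermediate
15 | TBS ester of (3E,7Z)‑3‑[(TBS‑oxy)methyl]‑7‑[(TBDPS‑oxy)methyl]‑9‑(TES‑oxy)nona‑3,7‑dienoic acid | CC[Si](CC)(CC)OC/C=C(/CC/C=C(/CO[Si](C)(C)C(C)(C)C)CC(=O)O[Si](C)(C)C(C)(C)C)CO[Si](c1ccccc1)(c1ccccc1)C(C)(C)C | intermediate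
16 | (3E,7Z)‑3‑[(TBS‑oxy)methyl]‑7‑[(TBDPS‑oxy)methyl]‑9‑(TES‑oxy)nona‑3,7‑dienoic acid | CC[Si](CC)(CC)OC/C=C(/CC/C=C(/CO[Si](C)(C)C(C)(C)C)CC(=O)O)CO[Si](c1ccccc1)(c1ccccc1)C(C)(C)C | intermediate
17 | 3‑tert‑butoxy‑3‑oxopropanoic acid (mono‑tert‑butyl malonate) | CC(C)(C)OC(=O)CC(=O)O | starting material
18 | 1‑imidazolide of acid 16 | CC[Si](CC)(CC)OC/C=C(/CC/C=C(/CO[Si](C)(C)C(C)(C)C)CC(=O)n1ccnc1)CO[Si](c1ccccc1)(c1ccccc1)C(C)(C)C | intermediate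
19 | tert‑butyl (5E,9Z)‑3‑oxo‑5‑[(TBS‑oxy)methyl]‑9‑[(TBDPS‑oxy)methyl]‑11‑(TES‑oxy)undeca‑5,9‑dienoate | CC[Si](CC)(CC)OC/C=C(/CC/C=C(/CO[Si](C)(C)C(C)(C)C)CC(=O)CC(=O)OC(C)(C)C)CO[Si](c1ccccc1)(c1ccccc1)C(C)(C)C | intermediate
20 | tert‑butyl (5E,9Z)‑11‑hydroxy‑3‑oxo‑5‑[(TBS‑oxy)methyl]‑9‑[(TBDPS‑oxy)methyl]undeca‑5,9‑dienoate | OC/C=C(/CC/C=C(/CO[Si](C)(C)C(C)(C)C)CC(=O)CC(=O)OC(C)(C)C)CO[Si](c1ccccc1)(c1ccccc1)C(C)(C)C | intermediate
21 | acylketene from 20 (O=C=CH–C(=O)– terminus in place of the tert‑butyl ester) | OC/C=C(/CC/C=C(/CO[Si](C)(C)C(C)(C)C)CC(=O)C=C=O)CO[Si](c1ccccc1)(c1ccccc1)C(C)(C)C | intermediate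
22 | (6E,10Z)‑6‑[(TBS‑oxy)methyl]‑10‑[(TBDPS‑oxy)methyl]‑1‑oxacyclododeca‑6,10‑diene‑2,4‑dione | O=C1CC(=O)C/C(CO[Si](C)(C)C(C)(C)C)=C\CC/C(CO[Si](c2ccccc2)(c2ccccc2)C(C)(C)C)=C/CO1 | intermediate
23 | methyl bromoacetate | COC(=O)CBr | starting material
24 | methyl 2‑{(6E,10Z)‑2,4‑dioxo‑6‑[(TBS‑oxy)methyl]‑10‑[(TBDPS‑oxy)methyl]‑1‑oxacyclododeca‑6,10‑dien‑3‑yl}acetate (C3 labile, keto form drawn) | O=C1C(CC(=O)OC)C(=O)C/C(CO[Si](C)(C)C(C)(C)C)=C\CC/C(CO[Si](c2ccccc2)(c2ccccc2)C(C)(C)C)=C/CO1 | intermediate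
25 | methyl 2‑{(1R,3Z,7E)‑10‑oxo‑4‑[(TBDPS‑oxy)methyl]‑8‑[(TBS‑oxy)methyl]cyclodeca‑3,7‑dien‑1‑yl}acetate | CC(C)(C)[Si](c2ccccc2)(c2ccccc2)OC/C1=C\C[C@H](CC(=O)OC)C(=O)C/C(CO[Si](C)(C)C(C)(C)C)=C\CC1 | intermediate
26 | methyl 2‑{(1R,3Z,7E,10S)‑10‑hydroxy‑4‑[(TBDPS‑oxy)methyl]‑8‑[(TBS‑oxy)methyl]cyclodeca‑3,7‑dien‑1‑yl}acetate | CC(C)(C)[Si](c2ccccc2)(c2ccccc2)OC/C1=C\C[C@H](CC(=O)OC)[C@@H](O)C/C(CO[Si](C)(C)C(C)(C)C)=C\CC1 | intermediate
27 | (3aR,5Z,9E,11aS)‑6‑[(TBDPS‑oxy)methyl]‑10‑[(TBS‑oxy)methyl]‑3a,4,7,8,11,11a‑hexahydrocyclodeca[b]furan‑2(3H)‑one (trans‑fused) | CC(C)(C)[Si](c3ccccc3)(c3ccccc3)OC/C1=C\C[C@@H]2CC(=O)O[C@H]2C/C(CO[Si](C)(C)C(C)(C)C)=C\CC1 | intermediate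
28 | 3‑[(dimethylamino)methyl] derivative of 27 (C3 epimers) | CC(C)(C)[Si](c3ccccc3)(c3ccccc3)OC/C1=C\C[C@@H]2C(CN(C)C)C(=O)O[C@H]2C/C(CO[Si](C)(C)C(C)(C)C)=C\CC1 | intermediate
29 | trimethylammonium iodide from 28 | CC(C)(C)[Si](c3ccccc3)(c3ccccc3)OC/C1=C\C[C@@H]2C(C[N+](C)(C)C)C(=O)O[C@H]2C/C(CO[Si](C)(C)C(C)(C)C)=C\CC1.[I-] | intermediate
30 | (3aR,5Z,9E,11aS)‑6‑[(TBDPS‑oxy)methyl]‑10‑[(TBS‑oxy)methyl]‑3‑methylidene‑3a,4,7,8,11,11a‑hexahydrocyclodeca[b]furan‑2(3H)‑one | CC(C)(C)[Si](c3ccccc3)(c3ccccc3)OC/C1=C\C[C@@H]2C(=C)C(=O)O[C@H]2C/C(CO[Si](C)(C)C(C)(C)C)=C\CC1 | intermediate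
31 | (3aR,5Z,9E,11aS)‑6‑[(TBDPS‑oxy)methyl]‑10‑(hydroxymethyl)‑3‑methylidene‑3a,4,7,8,11,11a‑hexahydrocyclodeca[b]furan‑2(3H)‑one | CC(C)(C)[Si](c3ccccc3)(c3ccccc3)OC/C1=C\C[C@@H]2C(=C)C(=O)O[C@H]2C/C(CO)=C\CC1 | intermediate
32 | [(3aR,5Z,9E,11aS)‑6‑[(TBDPS‑oxy)methyl]‑3‑methylidene‑2‑oxo‑2,3,3a,4,7,8,11,11a‑octahydrocyclodeca[b]furan‑10‑yl]methyl acetate | CC(C)(C)[Si](c3ccccc3)(c3ccccc3)OC/C1=C\C[C@@H]2C(=C)C(=O)O[C@H]2C/C(COC(C)=O)=C\CC1 | intermediate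
33 | [(3aR,5Z,9E,11aS)‑6‑(hydroxymethyl)‑3‑methylidene‑2‑oxo‑2,3,3a,4,7,8,11,11a‑octahydrocyclodeca[b]furan‑10‑yl]methyl acetate | OC/C1=C\C[C@@H]2C(=C)C(=O)O[C@H]2C/C(COC(C)=O)=C\CC1 | intermediate
34 | ethyl 2‑(hydroxymethyl)prop‑2‑enoate | C=C(CO)C(=O)OCC | starting material
35 | ethyl 2‑[(TBS‑oxy)methyl]prop‑2‑enoate | C=C(CO[Si](C)(C)C(C)(C)C)C(=O)OCC | intermediate
36 | 2‑[(TBS‑oxy)methyl]prop‑2‑enoic acid | C=C(CO[Si](C)(C)C(C)(C)C)C(=O)O | intermediate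
37 | [(3aR,5Z,9E,11aS)‑10‑(acetoxymethyl)‑3‑methylidene‑2‑oxo‑2,3,3a,4,7,8,11,11a‑octahydrocyclodeca[b]furan‑6‑yl]methyl 2‑[(TBS‑oxy)methyl]prop‑2‑enoate | C=C(CO[Si](C)(C)C(C)(C)C)C(=O)OC/C1=C\C[C@@H]2C(=C)C(=O)O[C@H]2C/C(COC(C)=O)=C\CC1 | intermediate
38 | [(3aR,5Z,9E,11aS)‑10‑(acetoxymethyl)‑3‑methylidene‑2‑oxo‑2,3,3a,4,7,8,11,11a‑octahydrocyclodeca[b]furan‑6‑yl]methyl 2‑(hydroxymethyl)prop‑2‑enoate | C=C(CO)C(=O)OC/C1=C\C[C@@H]2C(=C)C(=O)O[C@H]2C/C(COC(C)=O)=C\CC1 | target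

**Counts**

Total step count: 23. Longest linear sequence: 20 steps (1–3, 5–19, 22, 23).

**Steps most likely to fail**

Step 14 (proposed new method). The zwitterion may collapse between molecules (oligomers), lose a β‑hydrogen from the π‑allyl unit to give a diene, transfer a proton to form the C9 dienolate, scramble the syn/anti geometry of the allyl unit, or show poor enantioface selection at C7. The fallback uses known chemistry, sets out from 20 and returns at 25. Compound 20 is alkylated with methyl bromoacetate (K2CO3, acetone) to the α‑substituted β‑keto ester F1, and its alcohol is converted with ClCO2Me/pyridine into the allylic methyl carbonate F2. An intramolecular Tsuji–Trost allylic alkylation (Pd(PPh3)4, THF, 65 °C, 2 mM) then closes the ten‑membered ring directly at the primary allyl terminus to give the quaternary β‑keto ester F3. Cleavage of the tert‑butyl ester (Me3SiOTf, 2,6‑lutidine, then pH 7 buffer, 35 °C) with decarboxylation gives racemic ketone, that is 25 together with its (1S)‑enantiomer F4. Step 15 then also serves as the resolution: F4 ends as the cis‑lactone F5, which is removed by chromatography, and enantiopure material continues from 27 at no more than half the throughput.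

Step 12. The acylketene may be captured between molecules, or tert‑butanol may add back, so that oligomers form instead of the 12‑membered ring. The fallback sets out from 16 and returns at 22. Acid 16 is condensed with Meldrum's acid (EDC·HCl, DMAP, CH2Cl2) to the acyl Meldrum's acid F6, and the TES ether is removed (pyridinium p‑toluenesulfonate, MeOH, 0 °C) to give the hydroxy acyl Meldrum's acid F7. Heating F7 in benzene (80 °C, 1 mM) releases the same acylketene by irreversible loss of acetone and CO2, 30 °C lower and without a nucleophilic by‑product, and gives 22.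

Step 15. Hydride delivery may be governed by the ring conformation rather than by the catalyst (poor facial selectivity at C8), giving mainly the 8‑epimer. The fallback sets out from 25 and returns at 27. Ketone 25 is reduced under substrate control with lithium tri‑sec‑butylborohydride (THF, −78 °C) to the (10R)‑hydroxy ester F8, which closes to the cis‑lactone F9. Saponification (LiOH, THF/H2O, acidification to pH 5 at 0 °C) gives the hydroxy acid F10, and a Mitsunobu lactonisation (PPh3, DIAD, toluene, 0 → 23 °C) closes the lactone with inversion at C8 to give 27.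

**Further compounds**

F1 | step 14 | tert‑butyl (5E,9Z)‑11‑hydroxy‑2‑(2‑methoxy‑2‑oxoethyl)‑3‑oxo‑5‑[(TBS‑oxy)methyl]‑9‑[(TBDPS‑oxy)methyl]undeca‑5,9‑dienoate | OC/C=C(/CC/C=C(/CO[Si](C)(C)C(C)(C)C)CC(=O)C(CC(=O)OC)C(=O)OC(C)(C)C)CO[Si](c1ccccc1)(c1ccccc1)C(C)(C)C
F2 | step 14 | methyl carbonate of F1 at the C11 hydroxyl | COC(=O)OC/C=C(/CC/C=C(/CO[Si](C)(C)C(C)(C)C)CC(=O)C(CC(=O)OC)C(=O)OC(C)(C)C)CO[Si](c1ccccc1)(c1ccccc1)C(C)(C)C
F3 | step 14 | tert‑butyl (3Z,7E)‑1‑(2‑methoxy‑2‑oxoethyl)‑10‑oxo‑4‑[(TBDPS‑oxy)methyl]‑8‑[(TBS‑oxy)methyl]cyclodeca‑3,7‑diene‑1‑carboxylate (racemic) | CC(C)(C)[Si](c2ccccc2)(c2ccccc2)OC/C1=C\CC(CC(=O)OC)(C(=O)OC(C)(C)C)C(=O)C/C(CO[Si](C)(C)C(C)(C)C)=C\CC1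
F4 | step 14 | methyl 2‑{(1S,3Z,7E)‑10‑oxo‑4‑[(TBDPS‑oxy)methyl]‑8‑[(TBS‑oxy)methyl]cyclodeca‑3,7‑dien‑1‑yl}acetate (enantiomer of 25) | CC(C)(C)[Si](c2ccccc2)(c2ccccc2)OC/C1=C\C[C@@H](CC(=O)OC)C(=O)C/C(CO[Si](C)(C)C(C)(C)C)=C\CC1
F5 | step 14 | (3aS,5Z,9E,11aS)‑6‑[(TBDPS‑oxy)methyl]‑10‑[(TBS‑oxy)methyl]‑3a,4,7,8,11,11a‑hexahydrocyclodeca[b]furan‑2(3H)‑one (cis‑fused) | CC(C)(C)[Si](c3ccccc3)(c3ccccc3)OC/C1=C\C[C@H]2CC(=O)O[C@H]2C/C(CO[Si](C)(C)C(C)(C)C)=C\CC1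
F6 | step 12 | acyl Meldrum's acid from 16 (5‑acyl‑2,2‑dimethyl‑1,3‑dioxane‑4,6‑dione, TES ether) | CC[Si](CC)(CC)OC/C=C(/CC/C=C(/CO[Si](C)(C)C(C)(C)C)CC(=O)C1C(=O)OC(C)(C)OC1=O)CO[Si](c1ccccc1)(c1ccccc1)C(C)(C)C
F7 | step 12 | acyl Meldrum's acid with free C6 hydroxyl | OC/C=C(/CC/C=C(/CO[Si](C)(C)C(C)(C)C)CC(=O)C1C(=O)OC(C)(C)OC1=O)CO[Si](c1ccccc1)(c1ccccc1)C(C)(C)C
F8 | step 15 | methyl 2‑{(1R,3Z,7E,10R)‑10‑hydroxy‑4‑[(TBDPS‑oxy)methyl]‑8‑[(TBS‑oxy)methyl]cyclodeca‑3,7‑dien‑1‑yl}acetate | CC(C)(C)[Si](c2ccccc2)(c2ccccc2)OC/C1=C\C[C@H](CC(=O)OC)[C@H](O)C/C(CO[Si](C)(C)C(C)(C)C)=C\CC1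
F9 | step 15 | (3aR,5Z,9E,11aR)‑6‑[(TBDPS‑oxy)methyl]‑10‑[(TBS‑oxy)methyl]‑3a,4,7,8,11,11a‑hexahydrocyclodeca[b]furan‑2(3H)‑one (cis‑fused) | CC(C)(C)[Si](c3ccccc3)(c3ccccc3)OC/C1=C\C[C@@H]2CC(=O)O[C@@H]2C/C(CO[Si](C)(C)C(C)(C)C)=C\CC1
F10 | step 15 | 2‑{(1R,3Z,7E,10R)‑10‑hydroxy‑4‑[(TBDPS‑oxy)methyl]‑8‑[(TBS‑oxy)methyl]cyclodeca‑3,7‑dien‑1‑yl}acetic acid | CC(C)(C)[Si](c2ccccc2)(c2ccccc2)OC/C1=C\C[C@H](CC(=O)O)[C@H](O)C/C(CO[Si](C)(C)C(C)(C)C)=C\CC1
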